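**Plan**
1. Disconnections, in order: the aryl ester C–O bond (phenol plus (S)-3-acetoxybutanoic acid), the acrylate C=C bond (Wittig), then, one oxidation level below the arene, the C1–C2 and C5–C6 bonds of ring A ([4+2]), and last the O–Si bond and the α-methylene C=C of the diene.
2. Enabling feature: ring A is numbered from C1 (carrying the propenoate carbon) through C3 (prenyl) to C4 (oxygen). C3 and C4 are neighbours and C1 is para to C4, so C2–C5 map onto a 2-oxy-3-alkylbuta-1,3-diene and C1/C6 onto a formyl-substituted alkyne.
3. Forward: an acyclic C8 ketone is α-methylenated and silylated to the diene, cycloaddition with propynal closes ring A (the only ring) and DDQ aromatises it. The acrylate arm is then attached by Wittig olefination, and the phenol is unmasked and acylated last.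
4. Stereochemistry: the single (S) stereocentre is bought with (S)-3-hydroxybutanoic acid and is never a reacting centre; the (E)-alkene comes from the stabilised ylide.

Key step: step 3

Remark: propynal is taken as a commercial reagent (stabilised solution, distilled cold before use), and the direct methylenation is assumed to follow the usual Mannich preference for the more substituted α-carbon of a methyl ketone.

**Step 1**
Reactants: 1 6-methylhept-5-en-2-one
Product: 3 6-methyl-3-methylidenehept-5-en-2-one, via Mannich base 2 (not isolated)
Conditions: (CH2O)n, i-Pr2NH2 O2CCF3 (1 equiv), CF3CO2H (0.1 equiv), THF, reflux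
Reagents that add atoms: paraformaldehyde (used as formaldehyde), C=O
Why: Under acid the methyl ketone reacts through its more substituted enol, so the iminium ion from formaldehyde and diisopropylamine should attack C3, and E1cB loss of the amine from Mannich base 2 should give the α-methylene ketone (direct α-methylenation, Mannich reaction).

**Step 2**
Reactants: 3 6-methyl-3-methylidenehept-5-en-2-one
Product: 4 tert-butyldimethyl[(6-methyl-3-methylidenehepta-1,5-dien-2-yl)oxy]silane
Conditions: TBSOTf, Et3N, CH2Cl2, 0 °C; filtration through Et3N-deactivated silica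
Reagents that add atoms: tert-butyldimethylsilyl trifluoromethanesulfonate (TBSOTf), CC(C)(C)[Si](C)(C)OS(=O)(=O)C(F)(F)F
Why: After O-silylation of the ketone, triethylamine can remove a proton only from the methyl group, because C3 carries no hydrogen, so the cross-conjugated 2-silyloxy-1,3-diene should form (silyl enol ether formation with a silyl triflate).

**Step 3**
Reactants: 4 tert-butyldimethyl[(6-methyl-3-methylidenehepta-1,5-dien-2-yl)oxy]silane; 5 propynal
Product: 6 4-(tert-butyldimethylsilyloxy)-5-(3-methylbut-2-enyl)cyclohexa-1,4-diene-1-carbaldehyde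
Conditions: toluene, 2,6-di-tert-butyl-4-methylphenol (trace), sealed tube, dark, 60 °C; volatiles removed, crude used directly
Reagents that add atoms: none
Why: The electron-rich silyloxydiene 4 (HOMO) and the electron-poor ynal 5 (LUMO) should combine in a concerted, asynchronous, suprafacial thermal [4+2] cycloaddition that forms the C1–C2 and C5–C6 bonds in one event and leaves a cyclohexa-1,4-diene one oxidation level below the arene. The closest known reaction type is the Diels–Alder reaction of 2-silyloxy-1,3-dienes with acetylenic aldehydes and esters. Ring A closes by an intermolecular [4+2] annulation in which C2–C5 come from the diene and C1 and C6 from the alkyne. No stereocentre is formed. The step needs the aldehyde para to the silyloxy group: the oxygen donor places the largest HOMO coefficient on the CH2 next to the C–O carbon (C5), which bonds to the β-carbon of propynal (C6, largest LUMO coefficient), and this should outweigh the weaker opposite bias of the 3-alkyl group. The 2,3-disubstitution favours the s-cis conformer, and the isolated trisubstituted prenyl alkene is neither part of the diene nor activated as a dienophile.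

**Step 4**
Reactants: 6 4-(tert-butyldimethylsilyloxy)-5-(3-methylbut-2-enyl)cyclohexa-1,4-diene-1-carbaldehyde
Product: 7 4-(tert-butyldimethylsilyloxy)-3-(3-methylbut-2-enyl)benzaldehyde
Conditions: DDQ (2,3-dichloro-5,6-dicyano-1,4-benzoquinone, 1.05 equiv), toluene, 0 °C to rt; filtration, basic alumina plug
Reagents that add atoms: none
Why: DDQ should abstract hydride from a doubly allylic ring CH2 of the cyclohexa-1,4-diene, and proton loss from the stabilised cyclohexadienyl cation gives the arene with the silyl ether intact (quinone dehydrogenation), one equivalent at low temperature sparing the prenyl CH2.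

**Step 5**
Reactants: 7 4-(tert-butyldimethylsilyloxy)-3-(3-methylbut-2-enyl)benzaldehyde; 8 methyl (triphenylphosphoranylidene)acetate
Product: 9 methyl (E)-3-[4-(tert-butyldimethylsilyloxy)-3-(3-methylbut-2-enyl)phenyl]prop-2-enoate
Conditions: toluene, 80 °C
Reagents that add atoms: none
Why: Wittig olefination of an aromatic aldehyde with a stabilised ylide passes through the less crowded anti oxaphosphetane, so the (E)-cinnamate should form.

**Step 6**
Reactants: 9 methyl (E)-3-[4-(tert-butyldimethylsilyloxy)-3-(3-methylbut-2-enyl)phenyl]prop-2-enoate
Product: 10 methyl (E)-3-[4-hydroxy-3-(3-methylbut-2-enyl)phenyl]prop-2-enoate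
Conditions: Bu4NF (1.1 equiv), AcOH (1.1 equiv), THF, 0 °C
Reagents that add atoms: none
Why: Fluoride attacks silicon of the aryl silyl ether and releases the phenol, while the acetic acid buffer keeps the phenoxide from touching the methyl ester or the acrylate (fluoride desilylation).

**Step 7**
Reactants: 11 (S)-3-hydroxybutanoic acid
Product: 12 (S)-3-acetoxybutanoic acid
Conditions: AcCl (neat, excess), 0 °C to rt; evaporation, aqueous work-up
Reagents that add atoms: acetyl chloride, CC(=O)Cl
Why: O-Acetylation of the secondary alcohol with an acid chloride breaks no bond at C3, so the (S) configuration is retained, and the base-free medium avoids β-elimination (acylation of a hydroxy acid).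

**Step 8**
Reactants: 10 methyl (E)-3-[4-hydroxy-3-(3-methylbut-2-enyl)phenyl]prop-2-enoate; 12 (S)-3-acetoxybutanoic acid
Product: 13 methyl (E)-3-[4-[(3S)-3-acetoxybutanoyl]oxy-3-(3-methylbut-2-enyl)phenyl]prop-2-enoate (CNP0290147.1)
Conditions: N,N'-dicyclohexylcarbodiimide (DCC, 1.1 equiv), 4-(dimethylamino)pyridine (0.1 equiv), CH2Cl2, 0 °C to rt
Reagents that add atoms: none
Why: In this Steglich esterification the carbodiimide activates acid 12, 4-(dimethylamino)pyridine relays the acyl group to the phenol oxygen of 10, and the stereocentre, being β to the carbonyl, is not enolisable, so (S) is carried into 13; low temperature and a catalytic amount of base should hold back β-elimination of acetate.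

**Compound list**
1 | 6-methylhept-5-en-2-one | CC(=O)CCC=C(C)C | starting material
2 | Mannich base, 3-[(diisopropylamino)methyl]-6-methylhept-5-en-2-one (racemic, not isolated) | CC(=O)C(CN(C(C)C)C(C)C)CC=C(C)C | intermediate
3 | 6-methyl-3-methylidenehept-5-en-2-one | CC(=O)C(=C)CC=C(C)C | intermediate
4 | tert-butyldimethyl[(6-methyl-3-methylidenehepta-1,5-dien-2-yl)oxy]silane | C=C(O[Si](C)(C)C(C)(C)C)C(=C)CC=C(C)C | intermediate
5 | propynal | C#CC=O | starting material
6 | 4-(tert-butyldimethylsilyloxy)-5-(3-methylbut-2-enyl)cyclohexa-1,4-diene-1-carbaldehyde | O=CC1=CCC(O[Si](C)(C)C(C)(C)C)=C(CC=C(C)C)C1 | intermediate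
7 | 4-(tert-butyldimethylsilyloxy)-3-(3-methylbut-2-enyl)benzaldehyde | O=Cc1ccc(O[Si](C)(C)C(C)(C)C)c(CC=C(C)C)c1 | intermediate
8 | methyl (triphenylphosphoranylidene)acetate | COC(=O)C=P(c1ccccc1)(c1ccccc1)c1ccccc1 | starting material
9 | methyl (E)-3-[4-(tert-butyldimethylsilyloxy)-3-(3-methylbut-2-enyl)phenyl]prop-2-enoate | COC(=O)/C=C/c1ccc(O[Si](C)(C)C(C)(C)C)c(CC=C(C)C)c1 | intermediate
10 | methyl (E)-3-[4-hydroxy-3-(3-methylbut-2-enyl)phenyl]prop-2-enoate | COC(=O)/C=C/c1ccc(O)c(CC=C(C)C)c1 | intermediate
11 | (S)-3-hydroxybutanoic acid | C[C@H](O)CC(=O)O | starting material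
12 | (S)-3-acetoxybutanoic acid | C[C@H](OC(C)=O)CC(=O)O | intermediate
13 | methyl (E)-3-[4-[(3S)-3-acetoxybutanoyl]oxy-3-(3-methylbut-2-enyl)phenyl]prop-2-enoate | COC(=O)/C=C/c1ccc(OC(=O)C[C@H](C)OC(C)=O)c(CC=C(C)C)c1 | target

**Step count and risks**
Total step count: 8. Longest linear sequence: 7 steps (steps 1–6 and 8); step 7 is a one-step side branch.

Steps most likely to fail:

Step 3 (key cycloaddition). Oligomerisation of the ynal and hydrolytic loss of the silyl enol ether may outrun the cycloaddition, and the 3-alkyl group may erode the para regiocontrol. The fallback sets out from diene 4 and uses a stable acetylenic ester that tolerates higher temperature, with the aldehyde oxidation level set after aromatisation. Diene 4 is heated with methyl propiolate (toluene, 110 °C, sealed tube) to give methyl 4-(tert-butyldimethylsilyloxy)-5-(3-methylbut-2-enyl)cyclohexa-1,4-diene-1-carboxylate F1. DDQ (toluene, 0 °C to rt) converts it to methyl 4-(tert-butyldimethylsilyloxy)-3-(3-methylbut-2-enyl)benzoate F2, at which stage any regioisomer can be removed by chromatography. Reduction with i-Bu2AlH (CH2Cl2, −78 °C) gives [4-(tert-butyldimethylsilyloxy)-3-(3-methylbut-2-enyl)phenyl]methanol F3, and MnO2 (CH2Cl2, rt) oxidises it to aldehyde 7, where the route is rejoined.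

Step 1 (direct methylenation). Aminomethylation may also take place at the methyl carbon or twice, and the volatile enone may dimerise by hetero-Diels–Alder reaction during isolation. The fallback sets out from ketone 1 and fixes the regiochemistry in a separate enol ether step, with a storable amine as the intermediate. Me3SiCl, NaI and Et3N in MeCN under equilibrating conditions should give the more substituted silyl enol ether, (Z)-trimethyl[(6-methylhepta-2,5-dien-2-yl)oxy]silane F4. Dimethyl(methylidene)ammonium iodide (CH2Cl2, rt) converts it to 3-[(dimethylamino)methyl]-6-methylhept-5-en-2-one F5, which is purified by acid–base extraction. Methyl iodide gives (2-acetyl-5-methylhex-4-en-1-yl)trimethylammonium iodide F6, and aqueous NaHCO3/CH2Cl2 eliminates trimethylamine to give enone 3 just before silylation, where the route is rejoined.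

Step 4 (aromatisation). The quinone may oxidise the benzylic–allylic CH2 of the prenyl chain, or its acidic hydroquinone may cleave the silyl enol ether before dehydrogenation. The fallback sets out from cycloadduct 6 and uses the silyl enol ether itself as the reacting handle in a Saegusa–Ito oxidation. Pd(OAc)2 (MeCN, rt) forms the palladium enolate, and β-hydride elimination followed by enolisation should give 4-hydroxy-3-(3-methylbut-2-enyl)benzaldehyde F7. Wittig olefination of this free phenol aldehyde with ylide 8 (toluene, 80 °C) gives phenol 10, where the route is rejoined; compounds 7 and 9 and step 6 are bypassed.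

**Further compounds**
F1 | step 3 | methyl 4-(tert-butyldimethylsilyloxy)-5-(3-methylbut-2-enyl)cyclohexa-1,4-diene-1-carboxylate | COC(=O)C1=CCC(O[Si](C)(C)C(C)(C)C)=C(CC=C(C)C)C1
F2 | step 3 | methyl 4-(tert-butyldimethylsilyloxy)-3-(3-methylbut-2-enyl)benzoate | COC(=O)c1ccc(O[Si](C)(C)C(C)(C)C)c(CC=C(C)C)c1
F3 | step 3 | [4-(tert-butyldimethylsilyloxy)-3-(3-methylbut-2-enyl)phenyl]methanol | OCc1ccc(O[Si](C)(C)C(C)(C)C)c(CC=C(C)C)c1
F4 | step 1 | (Z)-trimethyl[(6-methylhepta-2,5-dien-2-yl)oxy]silane | C/C(O[Si](C)(C)C)=C/CC=C(C)C
F5 | step 1 | 3-[(dimethylamino)methyl]-6-methylhept-5-en-2-one (racemic) | CC(=O)C(CN(C)C)CC=C(C)C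
F6 | step 1 | (2-acetyl-5-methylhex-4-en-1-yl)trimethylammonium iodide (racemic) | CC(=O)C(C[N+](C)(C)C)CC=C(C)C.[I-]
F7 | step 4 | 4-hydroxy-3-(3-methylbut-2-enyl)benzaldehyde | O=Cc1ccc(O)c(CC=C(C)C)c1
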